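## Retrosynthetic overview

1. Target acid ⇒ two C–C bonds made on one preformed 1,2-dioxane through peroxycarbenium ions: C3–CH2CO2H (silyl ketene acetal, cis to the C4 ethyl) and C6–Et (Et2Zn, trans to the C4 ethyl).
2. That 1,2-dioxane (acetal at C3, hemiketal at C6) ⇒ aerobic Co(acac)2-mediated ring expansion of a 2-methoxycyclobutanol: the C3–C6 bond is cut and O2 is inserted.
3. Cyclobutanol ⇒ side-chain alkylmagnesium chloride + (3S)-3-ethyl-2-methoxycyclobutanone, itself from a keteniminium/but-1-ene [2+2] under pyrrolidine-auxiliary control.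
4. Side chain ⇒ anti-SN2′ copper coupling of a (3S,4E)-heptenyl picolinate (pent-2-enal + Et2Zn) with the magnesium reagent of (R)-1-bromo-3-chloro-2-methylpropane.
5. Ring order: cyclobutane first (step 5), then the 1,2-dioxane by ring expansion (step 7); no other ring is made.

Assumption: the facial sense of step 1 (S alcohol from (−)-MIB) is as written; if it is opposite, the mirror-image catalyst is used with no other change. For step 5, the pyrrolidine enantiomer is chosen to deliver the 3S ketone.

Locants C1–C14 and O1–O2–C3–C4–C5–C6 are those of the target (C1 = CO2H). In the target the C3 acetic acid arm, the C4 ethyl and the C6 side chain are all cis; the C6 ethyl is trans to them.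

## Route

Step 1
Reactants: 1 (E)-pent-2-enal
Product: 3 (3S,4E)-hept-4-en-3-yl pyridine-2-carboxylate, via ethylzinc heptenolate 2 (not isolated)
Conditions: Et2Zn (1.5 equiv), (−)-MIB (4 mol %), hexane/toluene, 0 °C; then picolinoyl chloride hydrochloride (2 equiv), Et3N (4 equiv), DMAP (10 mol %), CH2Cl2, 0 °C → rt
Reagents that add atoms: diethylzinc CC[Zn]CC; picolinoyl chloride hydrochloride Cl.O=C(Cl)c1ccccn1
Why: Amino-alcohol-catalysed enantioselective addition of a dialkylzinc to an aldehyde (Noyori type) delivers ethyl to the Si face of the enal and sets the carbinol centre as S, and the ethylzinc alkoxide is acylated in the same flask so the volatile alcohol is never isolated.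

Step 2
Reactants: 4 (R)-3-bromo-2-methylpropan-1-ol
Product: 5 (R)-1-bromo-3-chloro-2-methylpropane
Conditions: NCS, PPh3, CH2Cl2, 0 °C → rt
Reagents that add atoms: N-chlorosuccinimide O=C1CCC(=O)N1Cl
Why: Appel-type chlorination (alkoxyphosphonium, SN2 by chloride at the primary carbon) leaves the stereocentre untouched, and it stays R because CH2Br outranks CH2Cl.

Step 3
Reactants: 5 (R)-1-bromo-3-chloro-2-methylpropane; 3 (3S,4E)-hept-4-en-3-yl pyridine-2-carboxylate
Product: 7 (2S,4R,5E)-1-chloro-4-ethyl-2-methyloct-5-ene, via chloroalkylmagnesium bromide 6 (not isolated)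
Conditions: Mg, THF, 0 °C (insertion into C–Br only); then CuBr·SMe2 (0.5 equiv per 6), 3 (0.5 equiv per 6), THF, −40 → 0 °C
Reagents that add atoms: none
Why: Copper-mediated anti-SN2′ allylic substitution of a picolinate by an alkylmagnesium halide: the pyridyl ester steers copper to the γ-carbon anti to the leaving group, so the S carbinol chirality is transferred to the new R centre (C10) and the E alkene forms, while C8 is carried in unchanged from 4.

Step 4
Reactants: 8 methoxyacetyl chloride; 9 trans-2,5-dimethylpyrrolidine, its enantiomer chosen for the 3S ketone of step 5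
Product: 10 1-(trans-2,5-dimethylpyrrolidin-1-yl)-2-methoxyethan-1-one
Conditions: Et3N, CH2Cl2, 0 °C
Reagents that add atoms: none
Why: N-Acylation of a secondary amine by an acid chloride installs the C2-symmetric auxiliary and creates no new stereocentre.

Step 5
Reactants: 10 1-(trans-2,5-dimethylpyrrolidin-1-yl)-2-methoxyethan-1-one; 11 but-1-ene
Product: 14 (3S)-3-ethyl-2-methoxycyclobutan-1-one, via keteniminium triflate 12 (not isolated), via cyclobutaniminium triflate 13 (not isolated)
Conditions: Tf2O (1.1 equiv), 2,4,6-collidine (1.2 equiv), but-1-ene (10 equiv), 1,2-dichloroethane, sealed tube, −20 → 70 °C; then aq NaHCO3, rt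
Reagents that add atoms: water O
Why: Ghosez keteniminium–alkene [2+2] cycloaddition: the central keteniminium carbon bonds to the CH2 terminus of butene so ethyl ends at C3 next to the methoxy carbon, the C2-symmetric pyrrolidine shields one face and sets C3 as S (target C4), the C2 methoxy centre forms as an inconsequential mixture, and hydrolysis frees the ketone.

Step 6
Reactants: 7 (2S,4R,5E)-1-chloro-4-ethyl-2-methyloct-5-ene; 14 (3S)-3-ethyl-2-methoxycyclobutan-1-one
Product: 16 (3S)-3-ethyl-1-[(2S,4R,5E)-4-ethyl-2-methyloct-5-en-1-yl]-2-methoxycyclobutan-1-ol, via alkylmagnesium chloride 15 (not isolated)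
Conditions: Mg turnings, THF, 45 °C; then 14, LaCl3·2LiCl (1 equiv), THF, −78 → 0 °C; aq NH4Cl
Reagents that add atoms: none
Why: 1,2-Addition of an alkylmagnesium halide to a strained ketone (LaCl3·2LiCl suppresses enolisation) gives the tertiary cyclobutanol; the new carbinol carbon and the methoxy carbon are epimer mixtures that are both erased in step 7, and the 3S ethyl centre is β to the carbonyl and cannot epimerise.

Step 7
Reactants: 16 (3S)-3-ethyl-1-[(2S,4R,5E)-4-ethyl-2-methyloct-5-en-1-yl]-2-methoxycyclobutan-1-ol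
Product: 18 (4S)-4-ethyl-6-[(2S,4R,5E)-4-ethyl-2-methyloct-5-en-1-yl]-3-methoxy-1,2-dioxan-6-ol, via hydroperoxy ketone 17 (not isolated)
Conditions: Co(acac)2 (0.3 equiv), O2 (1 atm), 1,2-dichloroethane, 40 °C
Reagents that add atoms: dioxygen O=O
Why: Aerobic oxidative ring expansion of a cyclobutanol (radical β-scission, not pericyclic): the trivalent cobalt alkoxide of 16 gives an alkoxyl radical, the ring bond to the methoxy-bearing carbon breaks to the stabilised α-methoxy radical, O2 is captured there and hydroperoxide 17 closes on the new ketone to the six-membered peroxide; C4 (S) is untouched and C3 and C6 form as anomer mixtures that are fixed only in steps 8 and 9.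

Step 8
Reactants: 18 (4S)-4-ethyl-6-[(2S,4R,5E)-4-ethyl-2-methyloct-5-en-1-yl]-3-methoxy-1,2-dioxan-6-ol
Product: 20 (4S,6R)-4,6-diethyl-6-[(2S,4R,5E)-4-ethyl-2-methyloct-5-en-1-yl]-3-methoxy-1,2-dioxane, via trimethylsilyl peroxyketal 19 (not isolated)
Conditions: TMSOTf (1.1 equiv), 2,6-lutidine (1.2 equiv), CH2Cl2, −78 °C; Et2Zn (3 equiv); then TMSOTf (1.1 equiv), −78 → −50 °C
Reagents that add atoms: diethylzinc CC[Zn]CC
Why: Proposed new method: Lewis-acid-triggered C-ethylation of a cyclic peroxyketal by a dialkylzinc — the hemiketal is first capped as silyl ketal 19 so that zinc never meets a free OH or OOH, TMSOTf then ionises the ketal-type C6 (faster than the acetal-type C3–OMe) to a tertiary peroxycarbenium ion, and ethyl is transferred from zinc along the axial trajectory of the chair that keeps the C4 ethyl equatorial, i.e. anti to the C4 ethyl, giving the 6R quaternary centre with the side chain cis to C4-Et; the closest known reaction types are allylsilane and silyl enol ether substitutions of peroxyketals through peroxycarbenium ions and dialkylzinc additions to cyclic oxocarbenium ions made from lactol derivatives.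

Step 9
Reactants: 20 (4S,6R)-4,6-diethyl-6-[(2S,4R,5E)-4-ethyl-2-methyloct-5-en-1-yl]-3-methoxy-1,2-dioxane; 21 acetic acid
Product: 24 2-[(3S,4S,6R)-4,6-diethyl-6-[(2S,4R,5E)-4-ethyl-2-methyloct-5-en-1-yl]-1,2-dioxan-3-yl]acetic acid (target), via ketene bis(trimethylsilyl) acetal 22 (not isolated), via trimethylsilyl ester 23 (not isolated)
Conditions: AcOH, LiN(iPr)2 (2.1 equiv), THF, −78 → 0 °C; TMSCl (2.2 equiv); filter, concentrate; then 20, TMSOTf (0.2 equiv), CH2Cl2, −78 °C; aq citric acid
Reagents that add atoms: none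
Why: Mukaiyama-type substitution of a peroxy acetal through the C3 peroxycarbenium ion: with the ring locked in the chair that keeps the C4 ethyl and the C6 side chain equatorial, the bis-silyl ketene acetal adds axially, cis to the C4 ethyl, giving 3S, and the silyl ester falls to the free acid on work-up, so the β-peroxy ester is never exposed to base.

## Compound list

1 | (E)-pent-2-enal | CC/C=C/C=O | starting material
2 | ethylzinc (3S,4E)-hept-4-en-3-olate (not isolated) | CC[C@H](O[Zn]CC)/C=C/CC | intermediate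
3 | (3S,4E)-hept-4-en-3-yl pyridine-2-carboxylate | CC[C@H](OC(=O)c1ccccn1)/C=C/CC | intermediate
4 | (R)-3-bromo-2-methylpropan-1-ol | BrC[C@H](C)CO | starting material
5 | (R)-1-bromo-3-chloro-2-methylpropane | BrC[C@H](C)CCl | intermediate
6 | (S)-(3-chloro-2-methylpropyl)magnesium bromide (not isolated) | Br[Mg]C[C@H](C)CCl | intermediate
7 | (2S,4R,5E)-1-chloro-4-ethyl-2-methyloct-5-ene | CC/C=C/[C@H](CC)C[C@H](C)CCl | intermediate
8 | methoxyacetyl chloride | COCC(=O)Cl | starting material
9 | trans-2,5-dimethylpyrrolidine (one enantiomer; structures 9, 10, 12 and 13 do not show its hand) | CC1CCC(C)N1 | starting material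
10 | 1-(trans-2,5-dimethylpyrrolidin-1-yl)-2-methoxyethan-1-one | COCC(=O)N1C(C)CCC1C | intermediate
11 | but-1-ene | C=CCC | starting material
12 | 1-(2-methoxyethenylidene)-trans-2,5-dimethylpyrrolidin-1-ium triflate (not isolated) | COC=C=[N+]1C(C)CCC1C.[O-]S(=O)(=O)C(F)(F)F | intermediate
13 | 1-[(3S)-3-ethyl-2-methoxycyclobutylidene]-trans-2,5-dimethylpyrrolidin-1-ium triflate (not isolated) | CC[C@H]1CC(=[N+]2C(C)CCC2C)C1OC.[O-]S(=O)(=O)C(F)(F)F | intermediate
14 | (3S)-3-ethyl-2-methoxycyclobutan-1-one (both C2 epimers) | O=C1C[C@H](CC)C1OC | intermediate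
15 | [(2S,4R,5E)-4-ethyl-2-methyloct-5-en-1-yl]magnesium chloride (not isolated) | CC/C=C/[C@H](CC)C[C@H](C)C[Mg]Cl | intermediate
16 | (3S)-3-ethyl-1-[(2S,4R,5E)-4-ethyl-2-methyloct-5-en-1-yl]-2-methoxycyclobutan-1-ol (epimers at C1 and C2) | CC/C=C/[C@H](CC)C[C@H](C)CC1(O)C[C@H](CC)C1OC | intermediate
17 | (2S,6S,8R,9E)-2,8-diethyl-1-hydroperoxy-1-methoxy-6-methyldodec-9-en-4-one (not isolated) | CC/C=C/[C@H](CC)C[C@H](C)CC(=O)C[C@H](CC)C(OC)OO | intermediate
18 | (4S)-4-ethyl-6-[(2S,4R,5E)-4-ethyl-2-methyloct-5-en-1-yl]-3-methoxy-1,2-dioxan-6-ol (target ring locants; anomers at C3 and C6) | CC/C=C/[C@H](CC)C[C@H](C)CC1(O)C[C@H](CC)C(OC)OO1 | intermediate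
19 | (4S)-4-ethyl-6-[(2S,4R,5E)-4-ethyl-2-methyloct-5-en-1-yl]-3-methoxy-6-(trimethylsilyloxy)-1,2-dioxane (not isolated) | CC/C=C/[C@H](CC)C[C@H](C)CC1(O[Si](C)(C)C)C[C@H](CC)C(OC)OO1 | intermediate
20 | (4S,6R)-4,6-diethyl-6-[(2S,4R,5E)-4-ethyl-2-methyloct-5-en-1-yl]-3-methoxy-1,2-dioxane (C3 anomers) | CC/C=C/[C@H](CC)C[C@H](C)C[C@]1(CC)C[C@H](CC)C(OC)OO1 | intermediate
21 | acetic acid | CC(=O)O | starting material
22 | 1,1-bis(trimethylsilyloxy)ethene (not isolated) | C=C(O[Si](C)(C)C)O[Si](C)(C)C | intermediate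
23 | trimethylsilyl 2-[(3S,4S,6R)-4,6-diethyl-6-[(2S,4R,5E)-4-ethyl-2-methyloct-5-en-1-yl]-1,2-dioxan-3-yl]acetate (not isolated) | CC/C=C/[C@H](CC)C[C@H](C)C[C@]1(CC)C[C@H](CC)[C@H](CC(=O)O[Si](C)(C)C)OO1 | intermediate
24 | 2-[(3S,4S,6R)-4,6-diethyl-6-[(2S,4R,5E)-4-ethyl-2-methyloct-5-en-1-yl]-1,2-dioxan-3-yl]acetic acid | CC/C=C/[C@H](CC)C[C@H](C)C[C@]1(CC)C[C@H](CC)[C@H](CC(=O)O)OO1 | target

## Step count and risk

Total step count: 9. Longest linear sequence: 6 steps (2, 3, 6, 7, 8, 9; the branches starting at step 1 or step 4 are equally long).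

The three steps most likely to fail:

Step 5. The methoxy-substituted keteniminium ion may form poorly or add to but-1-ene with low facial control. The fallback sets out from 11 and builds the ketone by desymmetrisation instead of an auxiliary. Dichloroketene (Cl3CCOCl, Zn, POCl3, Et2O) adds to but-1-ene to give 2,2-dichloro-3-ethylcyclobutan-1-one F1. Zn in AcOH removes both chlorines to give 3-ethylcyclobutan-1-one F2. Proline-catalysed α-aminoxylation with nitrosobenzene (the proline enantiomer that gives the 3S series) desymmetrises F2 to (2R,3S)-3-ethyl-2-[(phenylamino)oxy]cyclobutan-1-one F3. N–O cleavage (Zn, AcOH) gives (2R,3S)-3-ethyl-2-hydroxycyclobutan-1-one F4. O-Methylation (MeI, Ag2O) gives 14 as its trans isomer, where the route is rejoined.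

Step 7. For this tertiary, methoxy-substituted cyclobutanol the alkoxyl radical may form slowly, or the cobalt may decompose hydroperoxide 17 before it closes. The fallback sets out from 14 and 15 and reaches the same peroxide by polar chemistry. Baeyer–Villiger oxidation of 14 (mCPBA, NaHCO3, CH2Cl2; the methoxy-bearing carbon migrates) gives (4S)-4-ethyl-5-methoxyoxolan-2-one F5. Acid methanolysis (MeOH, TsOH) opens it to methyl (3S)-3-ethyl-4,4-dimethoxybutanoate F6. MeNH(OMe)·HCl with iPrMgCl gives (3S)-3-ethyl-N,4,4-trimethoxy-N-methylbutanamide F7. Addition of 15 gives (2S,6S,8R,9E)-2,8-diethyl-1,1-dimethoxy-6-methyldodec-9-en-4-one F8. Ethereal H2O2 with catalytic acid exchanges one methoxy group for OOH to give 17, which closes to 18, where the route is rejoined.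

Step 8 (the proposed new step). Possible failures are β-hydride reduction instead of ethyl transfer, attack at C3, O–O cleavage by zinc, or capture of the C6 cation by the side-chain alkene. The fallback uses only known chemistry and sets out from 18. The same C6 peroxycarbenium ion is trapped with (vinyloxy)trimethylsilane and catalytic TMSOTf (known silyl enol ether substitution of peroxyketals, same axial sense) to give 2-[(4S,6R)-4-ethyl-6-[(2S,4R,5E)-4-ethyl-2-methyloct-5-en-1-yl]-3-methoxy-1,2-dioxan-6-yl]acetaldehyde F9. Condensation with TsNHNH2 gives its 4-methylbenzenesulfonohydrazone F10. Reduction with catecholborane, then NaOAc·3H2O, turns CH2CH=N into CH2CH3 and gives 20, where the route is rejoined.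

## Further compounds

F1 | step 5 | 2,2-dichloro-3-ethylcyclobutan-1-one (racemic) | CCC1CC(=O)C1(Cl)Cl
F2 | step 5 | 3-ethylcyclobutan-1-one | CCC1CC(=O)C1
F3 | step 5 | (2R,3S)-3-ethyl-2-[(phenylamino)oxy]cyclobutan-1-one | O=C1C[C@H](CC)[C@H]1ONc1ccccc1
F4 | step 5 | (2R,3S)-3-ethyl-2-hydroxycyclobutan-1-one | O=C1C[C@H](CC)[C@H]1O
F5 | step 7 | (4S)-4-ethyl-5-methoxyoxolan-2-one | O=C1C[C@H](CC)C(OC)O1
F6 | step 7 | methyl (3S)-3-ethyl-4,4-dimethoxybutanoate | COC(=O)C[C@H](CC)C(OC)OC
F7 | step 7 | (3S)-3-ethyl-N,4,4-trimethoxy-N-methylbutanamide | CON(C)C(=O)C[C@H](CC)C(OC)OC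
F8 | step 7 | (2S,6S,8R,9E)-2,8-diethyl-1,1-dimethoxy-6-methyldodec-9-en-4-one | CC/C=C/[C@H](CC)C[C@H](C)CC(=O)C[C@H](CC)C(OC)OC
F9 | step 8 | 2-[(4S,6R)-4-ethyl-6-[(2S,4R,5E)-4-ethyl-2-methyloct-5-en-1-yl]-3-methoxy-1,2-dioxan-6-yl]acetaldehyde | CC/C=C/[C@H](CC)C[C@H](C)C[C@]1(CC=O)C[C@H](CC)C(OC)OO1
F10 | step 8 | 4-methylbenzenesulfonohydrazone of F9 | CC/C=C/[C@H](CC)C[C@H](C)C[C@]1(CC=NNS(=O)(=O)c2ccc(C)cc2)C[C@H](CC)C(OC)OO1
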